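**Assumption:** the cross-metathesis product 7 is expected as an E/Z mixture with the E isomer predominating. It is drawn and named as E, and both isomers converge in the hydrogenation of step 4.

## Analysis of the target

The target 9 is an achiral diaryl ketone: ring A is a benzene ring with the acyl group between two hydroxyls (a 2-acylresorcinol), and ring B is a guaiacyl ring (4-hydroxy-3-methoxyphenyl). The two rings are joined by an unbranched chain running from the carbonyl carbon C1 through eight methylenes to C9, which is benzylic to ring B. There is no stereocenter and no ring fusion, so the problems are regiochemical and concern functional-group compatibility, not configuration. The sensitive groups are the three free phenols (acidic, oxidizable, and activating both rings toward electrophiles) and the aryl ketone, which is hydrogen-bonded to the two ortho hydroxyls. The first difficulty is the position of the acyl group on ring A: it lies between the two oxygens, where direct electrophilic acylation of a meta-dioxygenated benzene does not go. The second is the eight-methylene tether, which has no functional group to guide its assembly and should leave none behind. The strategy rests on two facts: ring B with C9 and C8 is the carbon skeleton of eugenol up to its alkene carbon, and ring A with C1 and C2 is 2',6'-dihydroxyacetophenone with the carbonyl already in the correct place. Only the five methylenes C3 to C7 have to be inserted, and the chain can be closed at C7–C8 through a double bond that is then saturated.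

## Retrosynthetic reasoning

**9 to 8.** The two phenols of ring A are revealed last by cleaving the O–CH2 bonds of two methoxymethyl acetals. Masking is needed because free ortho phenols would consume the base in the enolate chemistry that builds the chain. The acetal is chosen because it survives strong base, ruthenium alkylidenes and catalytic hydrogenation, and leaves under mild acid that touches nothing else in 9. The phenol of ring B needs no protection at any stage.

**8 to 7.** The saturated C7–C8 bond of 8 is traced back to the C7=C8 alkene of 7. This is a pure adjustment of oxidation level. It also removes any concern about alkene geometry, because both isomers of 7 give the same 8.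

**7 to 5 and 6.** The C7=C8 double bond is cut by a cross-metathesis transform, which is the central disconnection. It is placed here because the fragment on the ring B side then becomes eugenol 6, an inexpensive natural allylbenzene that carries ring B, C9 and C8 with every oxygen substituent in place. Its terminal methylene is expelled in the forward reaction together with the terminal methylene of the partner. The other fragment is the terminal alkene 5, which carries ring A and C1 to C7. A cut one bond closer to ring B would require a styrene partner and a different, less available arene. A cut further toward C1 would require a functionalized arylalkene that would itself have to be synthesized. The forward reaction must couple two unhindered monosubstituted alkenes selectively across, not with themselves, and must not let the allyl double bond of 6 migrate.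

**5 to 2 and 3.** The C2–C3 bond of 5 is cut to the enolate 4 of the methyl ketone 2 and the primary bromide 3. C2 is the only enolizable position of 2, because the other side of the carbonyl is the aryl carbon, so the site of deprotonation is not in doubt. The gain is that the awkward acyl position on ring A is never constructed: it is bought with 1.

**2 to 1.** Removal of the two acetal groups leads to commercial 1. The forward step must cap both hydroxyls, including the one held in a hydrogen bond to the carbonyl.

## Alternatives that were turned down

**Alternative 1:** Ring A is disconnected between the acyl-bearing carbon and one oxygen-bearing carbon. This gives the open-chain dioxo ester A2, methyl 15-[4-(benzyloxy)-3-methoxyphenyl]-5,7-dioxopentadecanoate. In the forward sense NaOMe deprotonates the C6 methylene between the two ketones, and the carbanion attacks the ester carbonyl in a Dieckmann-type closure to the triketone A1. A1 would then be dehydrogenated to the aromatic ring and debenzylated to 9.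
- For it: it follows polyketide logic, it places the acyl group between the two oxygens by construction, and ring A needs no protecting group. On the regiochemistry of ring A it is as secure as the chosen route.
- Against it: A2 is a long 1,3-dicarbonyl chain that needs several carbon–carbon bond formations of its own. The aromatization of A1 is an oxidation of a strongly enolized, chelated triketone (Hg(OAc)2, halogenation and elimination, or a quinone oxidant), and it must not attack the electron-rich ring B or its benzylic C9.
- Comparison: the chosen strategy buys ring A aromatic and already acylated, so it avoids both the assembly of A2 and the change of oxidation level, and it is several steps shorter.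

**Alternative 2:** Ring A is disconnected at two adjacent bonds, the aryl–oxygen bond and the aryl–carbonyl bond. In the forward sense CsF liberates the aryne A5, 3-(benzyloxy)benzyne, from the silyl triflate A6, 3-(benzyloxy)-2-(trimethylsilyl)phenyl trifluoromethanesulfonate. The carboxylate of the acid A4, 9-[4-(benzyloxy)-3-methoxyphenyl]nonanoic acid, adds through oxygen at the aryne carbon remote from the benzyloxy group. The aryl anion formed next to that group then takes over the acyl group, giving the ortho-hydroxy ketone A3.
- For it: two bonds to ring A form in one operation, and the benzyloxy group steers the addition so that the acyl group ends between the two oxygens. In bond-forming economy at ring A this is stronger than the chosen route.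
- Against it: the acyl shift passes through a strained four-membered transition state and competes with simple protonation of the aryl anion, which ends in an aryl ester. A6 must be made in several steps. A4 still contains the whole chain, so the tether problem is only moved.
- Comparison: the chosen strategy gives up the double bond formation at ring A but uses three commercial building blocks and a catalytic coupling whose only by-product is a gas.

**Alternative 3:** The C2–C3 bond is disconnected to the methyl ketone A7, 2',6'-bis(benzyloxy)acetophenone, and the alcohol A8, 7-[4-(benzyloxy)-3-methoxyphenyl]heptan-1-ol. In the forward sense [Cp*IrCl2]2 and KOH dehydrogenate A8 to the aldehyde, aldol condensation with A7 gives an enone, and the iridium hydride returns the hydrogen to give the saturated ketone A9. A single hydrogenolysis then gives 9.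
- For it: water is the only by-product, and the chain comes out saturated without a separate reduction. Ketones with two ortho substituents are good substrates, because the twisted carbonyl resists self-condensation and reduction. In redox economy at the coupling, and in having no alkene that could migrate, this is stronger than the chosen route.
- Against it: A8 is not a commercial compound. Its seven-carbon tether to ring B must be built first, which costs the steps saved at the coupling, and the coupling runs in hot alkali.
- Comparison: the chosen strategy cuts the same C2–C3 bond with a commercial six-carbon bromide and leaves the link to ring B to eugenol, so that no fragment needs more than two steps of preparation.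

Key step: step 3

## Route

**Step 1**
Reactants: 1 2',6'-dihydroxyacetophenone
Product: 2 2',6'-bis(methoxymethoxy)acetophenone
Conditions: NaH (2.2 equiv), MOMCl (2.4 equiv), DMF, 0 °C → rt
Reagents that add atoms: chloromethyl methyl ether (MOMCl), COCCl
Why: Phenol O-alkylation (methoxymethyl ether formation); NaH deprotonates both hydroxyls, including the one hydrogen-bonded to the carbonyl, and the phenoxides displace chloride from the reactive α-chloro ether. Keeping the base close to two equivalents leaves the methyl ketone unenolized, so C-alkylation should not compete.

**Step 2**
Reactants: 2 2',6'-bis(methoxymethoxy)acetophenone; 3 6-bromohex-1-ene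
Product: 5 1-[2,6-bis(methoxymethoxy)phenyl]oct-7-en-1-one, via lithium enolate 4 (not isolated)
Conditions: LiN(i-Pr)2 (LDA, 1.1 equiv), THF, −78 °C; then 3 (1.5 equiv), DMPU, −78 °C → rt
Reagents that add atoms: none
Why: Ketone enolate alkylation; LDA removes a proton from the only α-carbon (C2) to give enolate 4, which displaces bromide from the unhindered primary carbon of 3 in an SN2 reaction that DMPU accelerates by breaking up the lithium aggregates. The carbonyl of 2 is twisted out of the ring plane and flanked by two ortho substituents, which should hold back aldol self-condensation while the alkylation proceeds.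

**Step 3**
Reactants: 5 1-[2,6-bis(methoxymethoxy)phenyl]oct-7-en-1-one; 6 eugenol
Product: 7 (E)-1-[2,6-bis(methoxymethoxy)phenyl]-9-(4-hydroxy-3-methoxyphenyl)non-7-en-1-one
Conditions: 6 (3 equiv), second-generation Grubbs catalyst (H2IMes)(PCy3)Cl2Ru=CHPh (5 mol%), 1,4-benzoquinone (10 mol%), CH2Cl2, 40 °C, argon sweep
Reagents that add atoms: none
Why: Olefin cross-metathesis by the Chauvin mechanism: after loss of PCy3 the ruthenium alkylidene undergoes [2+2] cycloaddition and cycloreversion with the terminal alkene of one partner, and the new alkylidene repeats the sequence with the other partner, releasing 7 and a ruthenium methylidene that carries the chain while ethylene leaves the solution. The closest known reaction type is the ruthenium-catalysed cross-metathesis of allylbenzenes, eugenol among them, with unbranched terminal alkenes. No ring is closed and no stereocenter is formed; the alkene should be mainly E under thermodynamic control, which is of no consequence because step 4 saturates it. The first selectivity needed is cross-coupling over the two self-metathesis products: both partners are unhindered monosubstituted alkenes of similar reactivity, so the outcome is statistical, and a threefold excess of inexpensive 6 should channel most of 5 into 7, while the symmetrical dimer of 5 stays metathesis-active and can be resubmitted with 6. The second is the absence of double-bond migration: a ruthenium hydride would move the allyl double bond into conjugation with ring B and a later metathesis would then excise one carbon, so 1,4-benzoquinone is added to intercept hydrides and the temperature is kept at 40 °C. The ketone is five methylenes away from the alkene and sterically shielded, and the acetals and the free phenol of 6 are functional groups that this catalyst tolerates.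

**Step 4**
Reactants: 7 (E)-1-[2,6-bis(methoxymethoxy)phenyl]-9-(4-hydroxy-3-methoxyphenyl)non-7-en-1-one
Product: 8 1-[2,6-bis(methoxymethoxy)phenyl]-9-(4-hydroxy-3-methoxyphenyl)nonan-1-one
Conditions: H2 (1 atm), 10% Pd/C, EtOAc, rt
Reagents that add atoms: none
Why: Heterogeneous catalytic hydrogenation; the 1,2-disubstituted alkene is reduced quickly at atmospheric pressure, and both geometric isomers give the same product. The aryl ketone is twisted out of conjugation and shielded by two ortho substituents, so it should not be reduced under these mild neutral conditions, and the acetals and the phenol are inert.

**Step 5**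
Reactants: 8 1-[2,6-bis(methoxymethoxy)phenyl]-9-(4-hydroxy-3-methoxyphenyl)nonan-1-one
Product: 9 1-(2,6-dihydroxyphenyl)-9-(4-hydroxy-3-methoxyphenyl)nonan-1-one
Conditions: HCl (3 M aq.), MeOH, 50 °C
Reagents that add atoms: none
Why: Acid-catalysed acetal cleavage (methanolysis of the methoxymethyl ethers); protonation and loss of each phenol gives a methoxymethyl cation that the large excess of methanol captures as dimethoxymethane. Nothing else in 8 is acid-labile, and the freed hydroxyls are stabilized by hydrogen bonding to the carbonyl.

## Compound list

1 | 2',6'-dihydroxyacetophenone | CC(=O)c1c(O)cccc1O | starting material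
2 | 2',6'-bis(methoxymethoxy)acetophenone | CC(=O)c1c(OCOC)cccc1OCOC | intermediate
3 | 6-bromohex-1-ene | C=CCCCCBr | starting material
4 | lithium 1-[2,6-bis(methoxymethoxy)phenyl]ethen-1-olate (lithium enolate of 2) | [Li]OC(=C)c1c(OCOC)cccc1OCOC | intermediate
5 | 1-[2,6-bis(methoxymethoxy)phenyl]oct-7-en-1-one | C=CCCCCCC(=O)c1c(OCOC)cccc1OCOC | intermediate
6 | eugenol (4-allyl-2-methoxyphenol) | C=CCc1ccc(O)c(OC)c1 | starting material
7 | (E)-1-[2,6-bis(methoxymethoxy)phenyl]-9-(4-hydroxy-3-methoxyphenyl)non-7-en-1-one | COc1cc(C/C=C/CCCCCC(=O)c2c(OCOC)cccc2OCOC)ccc1O | intermediate
8 | 1-[2,6-bis(methoxymethoxy)phenyl]-9-(4-hydroxy-3-methoxyphenyl)nonan-1-one | COc1cc(CCCCCCCCC(=O)c2c(OCOC)cccc2OCOC)ccc1O | intermediate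
9 | 1-(2,6-dihydroxyphenyl)-9-(4-hydroxy-3-methoxyphenyl)nonan-1-one | COc1cc(CCCCCCCCC(=O)c2c(O)cccc2O)ccc1O | target

## Step count and risks

Total step count: 5. Longest linear sequence: 5 steps (1 → 2 → 5 → 7 → 8 → 9); 3 and 6 enter as purchased.

**Step 3 (key step).** The most likely failure is poor cross-selectivity, with much of 5 diverted into self-metathesis. The second is migration of the allyl double bond under ruthenium hydride catalysis, followed by metathesis that shortens the chain by one carbon and gives a homologue that is hard to separate.
Fallback: a B-alkyl Suzuki–Miyaura coupling replaces the metathesis and attaches ring B directly to C9. It sets out from 2, whose enolate 4 is alkylated with 7-bromohept-1-ene (LDA, THF, DMPU) to give 1-[2,6-bis(methoxymethoxy)phenyl]non-8-en-1-one F1. Hydroboration of the terminal alkene with 9-BBN (THF, 0 °C → rt) gives the alkylborane 9-{9-[2,6-bis(methoxymethoxy)phenyl]-9-oxononyl}-9-borabicyclo[3.3.1]nonane F2, which is not isolated. It is coupled with commercial 1-(benzyloxy)-4-bromo-2-methoxybenzene (PdCl2(dppf), aqueous K3PO4, DMF, 60 °C) to give 9-[4-(benzyloxy)-3-methoxyphenyl]-1-[2,6-bis(methoxymethoxy)phenyl]nonan-1-one F3. Hydrogenolysis of the benzyl ether (H2, Pd/C, EtOAc) gives 8, where the route is rejoined before step 5.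

**Step 2.** Proton exchange between the product ketone and unreacted enolate 4 can lead to double alkylation at C2. The slow SN2 reaction of an unactivated bromide also leaves time for aldol self-condensation on warming.
Fallback: the simple enolate is replaced by a β-keto ester enolate, which alkylates cleanly once. It sets out from 2, which is acylated with dimethyl carbonate (NaH, THF, reflux) to give methyl 3-[2,6-bis(methoxymethoxy)phenyl]-3-oxopropanoate F4. Alkylation with 3 (K2CO3, NaI cat., DMF, 60 °C) gives methyl 2-[2,6-bis(methoxymethoxy)benzoyl]oct-7-enoate F5. Krapcho dealkoxycarbonylation (LiCl, DMSO, H2O, 140 °C) then gives 5, where the route is rejoined.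

**Step 5.** The methoxymethyl cation or formaldehyde released during cleavage can attack the electron-rich ring B or the freed ring A (ring alkylation or methylene bridging). Cleavage of the second acetal may also stop short.
Fallback: the protecting group is changed so that no acid step is needed. It sets out from 1, which is benzylated (BnBr, K2CO3, DMF, 60 °C) to give 2',6'-bis(benzyloxy)acetophenone F6. Enolate alkylation with 3 as in step 2 gives 1-[2,6-bis(benzyloxy)phenyl]oct-7-en-1-one F7. Cross-metathesis with 6 as in step 3 gives (E)-1-[2,6-bis(benzyloxy)phenyl]-9-(4-hydroxy-3-methoxyphenyl)non-7-en-1-one F8. A single hydrogenation (H2, Pd/C, EtOAc/MeOH) then saturates the alkene and removes both benzyl ethers, arriving directly at 9.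

**Step 4.** Over-reduction of the aryl ketone at the benzylic carbonyl is possible on prolonged exposure. Slow uptake is also possible if ruthenium residues from step 3 poison the palladium surface.
Fallback: the metal catalyst is replaced by diimide, which transfers hydrogen to carbon–carbon double bonds in a concerted way and does not reduce ketones. It is generated from 2-nitrobenzenesulfonyl hydrazide and Et3N in CH2Cl2 at rt. This fallback sets out from 7 and comes back at 8; it makes no new compound (F0).

## Further compounds

F1 | step 3 | 1-[2,6-bis(methoxymethoxy)phenyl]non-8-en-1-one | C=CCCCCCCC(=O)c1c(OCOC)cccc1OCOC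
F2 | step 3 | 9-{9-[2,6-bis(methoxymethoxy)phenyl]-9-oxononyl}-9-borabicyclo[3.3.1]nonane | O=C(CCCCCCCCB1C2CCCC1CCC2)c1c(OCOC)cccc1OCOC
F3 | step 3 | 9-[4-(benzyloxy)-3-methoxyphenyl]-1-[2,6-bis(methoxymethoxy)phenyl]nonan-1-one | COc1cc(CCCCCCCCC(=O)c2c(OCOC)cccc2OCOC)ccc1OCc1ccccc1
F4 | step 2 | methyl 3-[2,6-bis(methoxymethoxy)phenyl]-3-oxopropanoate | COC(=O)CC(=O)c1c(OCOC)cccc1OCOC
F5 | step 2 | methyl 2-[2,6-bis(methoxymethoxy)benzoyl]oct-7-enoate | COC(=O)C(CCCCC=C)C(=O)c1c(OCOC)cccc1OCOC
F6 | step 5 | 2',6'-bis(benzyloxy)acetophenone | CC(=O)c1c(OCc2ccccc2)cccc1OCc1ccccc1
F7 | step 5 | 1-[2,6-bis(benzyloxy)phenyl]oct-7-en-1-one | C=CCCCCCC(=O)c1c(OCc2ccccc2)cccc1OCc1ccccc1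
F8 | step 5 | (E)-1-[2,6-bis(benzyloxy)phenyl]-9-(4-hydroxy-3-methoxyphenyl)non-7-en-1-one | COc1cc(C/C=C/CCCCCC(=O)c2c(OCc3ccccc3)cccc2OCc2ccccc2)ccc1O
F0 | step 4 | none | none
A1 | alternative 1 | 2-{9-[4-(benzyloxy)-3-methoxyphenyl]nonanoyl}cyclohexane-1,3-dione | O=C1CCCC(=O)C1C(=O)CCCCCCCCc1ccc(OCc2ccccc2)c(OC)c1
A2 | alternative 1 | methyl 15-[4-(benzyloxy)-3-methoxyphenyl]-5,7-dioxopentadecanoate | COC(=O)CCCC(=O)CC(=O)CCCCCCCCc1ccc(OCc2ccccc2)c(OC)c1
A3 | alternative 2 | 1-[2-(benzyloxy)-6-hydroxyphenyl]-9-[4-(benzyloxy)-3-methoxyphenyl]nonan-1-one | COc1cc(CCCCCCCCC(=O)c2c(O)cccc2OCc2ccccc2)ccc1OCc1ccccc1
A4 | alternative 2 | 9-[4-(benzyloxy)-3-methoxyphenyl]nonanoic acid | COc1cc(CCCCCCCCC(=O)O)ccc1OCc1ccccc1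
A5 | alternative 2 | 3-(benzyloxy)benzyne | O(Cc1ccccc1)C1=CC=CC#C1
A6 | alternative 2 | 3-(benzyloxy)-2-(trimethylsilyl)phenyl trifluoromethanesulfonate | C[Si](C)(C)c1c(OCc2ccccc2)cccc1OS(=O)(=O)C(F)(F)F
A7 | alternative 3 | 2',6'-bis(benzyloxy)acetophenone | CC(=O)c1c(OCc2ccccc2)cccc1OCc1ccccc1
A8 | alternative 3 | 7-[4-(benzyloxy)-3-methoxyphenyl]heptan-1-ol | COc1cc(CCCCCCCO)ccc1OCc1ccccc1
A9 | alternative 3 | 1-[2,6-bis(benzyloxy)phenyl]-9-[4-(benzyloxy)-3-methoxyphenyl]nonan-1-one | COc1cc(CCCCCCCCC(=O)c2c(OCc3ccccc3)cccc2OCc2ccccc2)ccc1OCc1ccccc1
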